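**Plan**
- Ring E (like ring C) has five contiguous oxygens and one CH. Its C3–C6 match the four carbons of a squarate ester; C2–H and C1, which carries the ring D ether, match a 2-aryloxyvinyl unit.
- Retrosynthesis: the eighteen O–CH3 bonds are cut first, then the E–F ether (Ullmann) and the F–G ether (Chan–Lam–Evans). Ring E is then cut at C6–C1, back to a 4-(2-aryloxyvinyl)cyclobutenone.
- Further back, the C–D ether (Ullmann) is cut, ring C by the same cyclobutenone sequence, then the A–B ether (Ullmann).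
- Forward: A + B, ring C grown on the ring B phenol, ring D attached, ring E grown on the ring D phenol (key step), the F–G bromide attached, global demethylation.
- The enol ether is made Z by semihydrogenation of the alkynyl adduct, which avoids a β-aryloxyvinyllithium. The tertiary alkoxide is methylated in the flask, so the cyclization frees only the hindered hydroxyl.
- Stereochemistry: the target has no stereocentre. The cyclobutenone C4 is racemic and is lost on ring opening; the Z alkene comes from syn hydrogenation.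

Key step: step 13

Assumption: rings are lettered A (2,4,6-trihydroxyphenoxy end) to G (3,4,5-trihydroxyphenoxy end); all phenols are carried as methyl ethers because the squarate carbons arrive methoxylated.
Shorthand: "A–B aryloxy" is the 2,6-dimethoxy-4-(2,4,6-trimethoxyphenoxy)phenoxy group (phenol 5 less its hydroxyl hydrogen). "A–D aryloxy" is the 4-{6-[2,6-dimethoxy-4-(2,4,6-trimethoxyphenoxy)phenoxy]-2,3,4-trimethoxyphenoxy}-2,6-dimethoxyphenoxy group (phenol 16 less its hydroxyl hydrogen).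

Step 1
Reactants: 1 4-bromo-2,6-dimethoxyphenol
Product: 2 2-(benzyloxy)-5-bromo-1,3-dimethoxybenzene
Conditions: BnBr, K2CO3, DMF, rt
Reagents that add atoms: benzyl bromide, BrCc1ccccc1
Why: Williamson O-benzylation masks the hindered phenol so that the unhindered C–Br carbon can serve as the aryl donor for rings B and D.

Step 2
Reactants: 2 2-(benzyloxy)-5-bromo-1,3-dimethoxybenzene; 3 2,4,6-trimethoxyphenol
Product: 4 2-[4-(benzyloxy)-3,5-dimethoxyphenoxy]-1,3,5-trimethoxybenzene
Conditions: CuI (10 mol %), picolinic acid (20 mol %), K3PO4, DMSO, 90 °C, Ar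
Reagents that add atoms: none
Why: Ullmann diaryl ether synthesis, in a ligand system suited to di-ortho-substituted phenols, should join the hindered ring A phenoxide to the bromide carbon of 2, which is flanked only by hydrogens.

Step 3
Reactants: 4 2-[4-(benzyloxy)-3,5-dimethoxyphenoxy]-1,3,5-trimethoxybenzene
Product: 5 2,6-dimethoxy-4-(2,4,6-trimethoxyphenoxy)phenol
Conditions: H2 (1 atm), Pd/C, EtOAc–MeOH, rt
Reagents that add atoms: none
Why: Hydrogenolysis of the benzyl ether should free the ring B phenol while aryl methyl ethers and the diaryl ether stay intact.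

Step 4
Reactants: 5 2,6-dimethoxy-4-(2,4,6-trimethoxyphenoxy)phenol
Product: 6 2-{[(E)-1,2-dichloroethenyl]oxy}-1,3-dimethoxy-5-(2,4,6-trimethoxyphenoxy)benzene
Conditions: trichloroethylene (1.5 equiv), K2CO3, DMF, 70 °C
Reagents that add atoms: trichloroethylene, ClC=C(Cl)Cl
Why: Carbonate dehydrochlorinates the trichloroethylene reagent to dichloroacetylene, and anti addition of the phenoxide to it should give the (E)-1,2-dichlorovinyl ether, the established route from phenols to ynol ether precursors.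

Step 5
Reactants: 6 2-{[(E)-1,2-dichloroethenyl]oxy}-1,3-dimethoxy-5-(2,4,6-trimethoxyphenoxy)benzene; 7 dimethyl squarate
Product: 10 4-[(A–B aryloxy)ethynyl]-2,3,4-trimethoxycyclobut-2-en-1-one (racemic), via lithium acetylide 8 (not isolated), via lithium alkoxide 9 (not isolated)
Conditions: n-BuLi (2.05 equiv), THF, −78 °C; cannulate into 7, THF, −78 °C; MeOTf, −78 → 0 °C
Reagents that add atoms: methyl trifluoromethanesulfonate, COS(=O)(=O)C(F)(F)F
Why: Elimination of HCl and chlorine–lithium exchange should give the lithium aryloxyacetylide, which adds 1,2 to one squarate carbonyl (the standard entry to Moore substrates), and the tertiary alkoxide is then O-methylated by the triflate.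

Step 6
Reactants: 10 4-[(A–B aryloxy)ethynyl]-2,3,4-trimethoxycyclobut-2-en-1-one
Product: 11 4-[(Z)-2-(A–B aryloxy)ethenyl]-2,3,4-trimethoxycyclobut-2-en-1-one (racemic)
Conditions: H2 (1 atm), Pd/CaCO3 poisoned with Pb(OAc)2, quinoline, EtOAc, rt
Reagents that add atoms: none
Why: Lindlar semihydrogenation delivers both hydrogens syn on the poisoned surface and should stop at the (Z)-enol ether, the tetrasubstituted enone alkene being inert.

Step 7
Reactants: 11 4-[(Z)-2-(A–B aryloxy)ethenyl]-2,3,4-trimethoxycyclobut-2-en-1-one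
Product: 14 6-(A–B aryloxy)-2,3,4-trimethoxyphenol, via dienylketene 12 (not isolated), via cyclohexadienone 13 (not isolated)
Conditions: toluene, 110 °C, degassed
Reagents that add atoms: none
Why: Moore cyclization (conrotatory 4π opening with methoxy outward and alkenyl inward, disrotatory 6π closure, enolization) should build ring C with the ring B ether in place and free only the hindered phenol.

Step 8
Reactants: 14 6-(A–B aryloxy)-2,3,4-trimethoxyphenol; 2 2-(benzyloxy)-5-bromo-1,3-dimethoxybenzene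
Product: 15 1-(A–B aryloxy)-2-[4-(benzyloxy)-3,5-dimethoxyphenoxy]-3,4,5-trimethoxybenzene
Conditions: CuI (20 mol %), picolinic acid (40 mol %), K3PO4, DMSO, 100 °C, Ar
Reagents that add atoms: none
Why: Ullmann diaryl ether synthesis should arylate the ring C phenoxide, flanked by an aryloxy and a methoxy group, because the bromide carbon of 2 carries no ortho substituent.

Step 9
Reactants: 15 1-(A–B aryloxy)-2-[4-(benzyloxy)-3,5-dimethoxyphenoxy]-3,4,5-trimethoxybenzene
Product: 16 4-{6-[2,6-dimethoxy-4-(2,4,6-trimethoxyphenoxy)phenoxy]-2,3,4-trimethoxyphenoxy}-2,6-dimethoxyphenol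
Conditions: H2 (1 atm), Pd/C, EtOAc–MeOH, rt
Reagents that add atoms: none
Why: Benzyl ether hydrogenolysis should free the ring D phenol without touching methyl or diaryl ethers.

Step 10
Reactants: 16 4-{6-[2,6-dimethoxy-4-(2,4,6-trimethoxyphenoxy)phenoxy]-2,3,4-trimethoxyphenoxy}-2,6-dimethoxyphenol
Product: 17 (E)-1,2-dichloroethenyl ether of 16 (O–C(Cl)=CHCl in place of OH)
Conditions: trichloroethylene (1.5 equiv), K2CO3, DMF, 70 °C
Reagents that add atoms: trichloroethylene, ClC=C(Cl)Cl
Why: As in step 4, anti addition of the phenoxide to dichloroacetylene, made in the flask from the trichloroethylene reagent, should give the (E)-dichlorovinyl ether.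

Step 11
Reactants: 17 (E)-1,2-dichloroethenyl ether of 16; 7 dimethyl squarate
Product: 20 4-[(A–D aryloxy)ethynyl]-2,3,4-trimethoxycyclobut-2-en-1-one (racemic), via lithium acetylide 18 (not isolated), via lithium alkoxide 19 (not isolated)
Conditions: n-BuLi (2.05 equiv), THF, −78 °C; cannulate into 7, THF, −78 °C; MeOTf, −78 → 0 °C
Reagents that add atoms: methyl trifluoromethanesulfonate, COS(=O)(=O)C(F)(F)F
Why: The acetylide formation, 1,2-addition to the squarate and O-methylation of step 5 should repeat, since at −78 °C the vinylic deprotonation and Cl–Li exchange outrun lithiation of the methoxyarenes.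

Step 12
Reactants: 20 4-[(A–D aryloxy)ethynyl]-2,3,4-trimethoxycyclobut-2-en-1-one
Product: 21 4-[(Z)-2-(A–D aryloxy)ethenyl]-2,3,4-trimethoxycyclobut-2-en-1-one (racemic)
Conditions: H2 (1 atm), Pd/CaCO3 poisoned with Pb(OAc)2, quinoline, EtOAc, rt
Reagents that add atoms: none
Why: Lindlar semihydrogenation should give the (Z)-enol ether by syn addition and spare the cyclobutenone alkene and all aryl ethers.

Step 13
Reactants: 21 4-[(Z)-2-(A–D aryloxy)ethenyl]-2,3,4-trimethoxycyclobut-2-en-1-one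
Product: 24 6-(A–D aryloxy)-2,3,4-trimethoxyphenol, via dienylketene 22 (not isolated), via cyclohexadienone 23 (not isolated)
Conditions: toluene, 110 °C, degassed
Reagents that add atoms: none
Why: Heating opens the cyclobutenone by a conrotatory 4π electrocyclic reaction to dienylketene 22, whose ketene carbon then bonds to the aryloxy-bearing vinyl terminus in a thermal disrotatory 6π electrocyclization, and the resulting cyclohexadienone 23 enolizes to the phenol. The closest known reaction is the Moore cyclization of 4-alkenyl-4-alkoxycyclobutenones made from squarate esters. Ring E is the only ring closed; it forms in the 6π mode through the new C6–C1 bond, with the ring D ether oxygen already on C1. The one sp3 carbon of 23 arises without control and is erased by enolization, so no stereocentre has to be set. The step needs the alkenyl group to turn inward toward the ketene, and the C4 methoxy donor secures this by rotating outward under torquoselectivity; the linear ketene terminus should leave room for the inward-pointing aryloxy group of the Z alkene. Because C4 enters as a methyl ether, only the hydroxyl next to the ring D ether is freed, which is the one to be arylated next.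

Step 14
Reactants: 1 4-bromo-2,6-dimethoxyphenol; 25 (3,4,5-trimethoxyphenyl)boronic acid
Product: 26 5-bromo-1,3-dimethoxy-2-(3,4,5-trimethoxyphenoxy)benzene
Conditions: Cu(OAc)2 (2 equiv), pyridine, 4 Å molecular sieves, CH2Cl2, air, rt
Reagents that add atoms: none
Why: Chan–Lam–Evans oxidative coupling should arylate the di-ortho-substituted phenol at room temperature and leave the aryl bromide untouched for the next coupling.

Step 15
Reactants: 24 6-(A–D aryloxy)-2,3,4-trimethoxyphenol; 26 5-bromo-1,3-dimethoxy-2-(3,4,5-trimethoxyphenoxy)benzene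
Product: 27 1-(A–D aryloxy)-2-[3,5-dimethoxy-4-(3,4,5-trimethoxyphenoxy)phenoxy]-3,4,5-trimethoxybenzene (octadeca-O-methyl ether of the target)
Conditions: CuI (20 mol %), picolinic acid (40 mol %), K3PO4, DMSO, 100 °C, Ar
Reagents that add atoms: none
Why: Ullmann diaryl ether synthesis should join the hindered ring E phenoxide to the unhindered bromide carbon of the F–G unit, as in steps 2 and 8.

Step 16
Reactants: 27 octadeca-O-methyl ether of the target
Product: 28 target CNP0292517.0 (all eighteen OMe of 27 replaced by OH)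
Conditions: BBr3 (about 3 equiv per OMe), CH2Cl2, −78 °C → rt; then ice-water, Ar
Reagents that add atoms: none
Why: BBr3 cleaves aryl methyl ethers by bromide attack at the methyl carbon of the boron-complexed ether, whereas diaryl ether oxygens offer no sp3 carbon and should survive.

**Compound list**
1 | 4-bromo-2,6-dimethoxyphenol | COc1cc(Br)cc(OC)c1O | starting material
2 | 2-(benzyloxy)-5-bromo-1,3-dimethoxybenzene | COc1cc(Br)cc(OC)c1OCc1ccccc1 | intermediate
3 | 2,4,6-trimethoxyphenol | COc1cc(OC)c(O)c(OC)c1 | starting material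
4 | 2-[4-(benzyloxy)-3,5-dimethoxyphenoxy]-1,3,5-trimethoxybenzene | COc1cc(OC)c(Oc2cc(OC)c(OCc3ccccc3)c(OC)c2)c(OC)c1 | intermediate
5 | 2,6-dimethoxy-4-(2,4,6-trimethoxyphenoxy)phenol | COc1cc(OC)c(Oc2cc(OC)c(O)c(OC)c2)c(OC)c1 | intermediate
6 | 2-{[(E)-1,2-dichloroethenyl]oxy}-1,3-dimethoxy-5-(2,4,6-trimethoxyphenoxy)benzene | COc1cc(OC)c(Oc2cc(OC)c(O/C(Cl)=C\Cl)c(OC)c2)c(OC)c1 | intermediate
7 | dimethyl squarate | COC1=C(OC)C(=O)C1=O | starting material
8 | lithium (A–B aryloxy)acetylide (not isolated) | COc1cc(OC)c(Oc2cc(OC)c(OC#C[Li])c(OC)c2)c(OC)c1 | intermediate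
9 | lithium alkoxide of 4-[(A–B aryloxy)ethynyl]-4-hydroxy-2,3-dimethoxycyclobut-2-en-1-one (racemic, not isolated) | COC1=C(OC)C(O[Li])(C#COc2c(OC)cc(Oc3c(OC)cc(OC)cc3OC)cc2OC)C1=O | intermediate
10 | 4-[(A–B aryloxy)ethynyl]-2,3,4-trimethoxycyclobut-2-en-1-one (racemic) | COC1=C(OC)C(OC)(C#COc2c(OC)cc(Oc3c(OC)cc(OC)cc3OC)cc2OC)C1=O | intermediate
11 | 4-[(Z)-2-(A–B aryloxy)ethenyl]-2,3,4-trimethoxycyclobut-2-en-1-one (racemic) | COC1=C(OC)C(OC)(/C=C\Oc2c(OC)cc(Oc3c(OC)cc(OC)cc3OC)cc2OC)C1=O | intermediate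
12 | (3Z,5Z)-6-(A–B aryloxy)-2,3,4-trimethoxyhexa-1,3,5-trien-1-one (not isolated) | O=C=C(OC)/C(OC)=C(OC)\C=C/Oc1c(OC)cc(Oc2c(OC)cc(OC)cc2OC)cc1OC | intermediate
13 | 6-(A–B aryloxy)-2,3,4-trimethoxycyclohexa-2,4-dien-1-one (racemic, not isolated) | COC1=CC(Oc2c(OC)cc(Oc3c(OC)cc(OC)cc3OC)cc2OC)C(=O)C(OC)=C1OC | intermediate
14 | 6-(A–B aryloxy)-2,3,4-trimethoxyphenol | COc1cc(Oc2c(OC)cc(Oc3c(OC)cc(OC)cc3OC)cc2OC)c(O)c(OC)c1OC | intermediate
15 | 1-(A–B aryloxy)-2-[4-(benzyloxy)-3,5-dimethoxyphenoxy]-3,4,5-trimethoxybenzene | COc1cc(Oc2c(OC)cc(Oc3c(OC)cc(OC)cc3OC)cc2OC)c(Oc2cc(OC)c(OCc3ccccc3)c(OC)c2)c(OC)c1OC | intermediate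
16 | 4-{6-[2,6-dimethoxy-4-(2,4,6-trimethoxyphenoxy)phenoxy]-2,3,4-trimethoxyphenoxy}-2,6-dimethoxyphenol | COc1cc(Oc2c(OC)cc(Oc3c(OC)cc(OC)cc3OC)cc2OC)c(Oc2cc(OC)c(O)c(OC)c2)c(OC)c1OC | intermediate
17 | (E)-1,2-dichloroethenyl ether of 16 | COc1cc(Oc2c(OC)cc(Oc3c(OC)cc(OC)cc3OC)cc2OC)c(Oc2cc(OC)c(O/C(Cl)=C\Cl)c(OC)c2)c(OC)c1OC | intermediate
18 | lithium (A–D aryloxy)acetylide (not isolated) | COc1cc(Oc2c(OC)cc(Oc3c(OC)cc(OC)cc3OC)cc2OC)c(Oc2cc(OC)c(OC#C[Li])c(OC)c2)c(OC)c1OC | intermediate
19 | lithium alkoxide of 4-[(A–D aryloxy)ethynyl]-4-hydroxy-2,3-dimethoxycyclobut-2-en-1-one (racemic, not isolated) | COC1=C(OC)C(O[Li])(C#COc2c(OC)cc(Oc3c(OC)c(OC)c(OC)cc3Oc3c(OC)cc(Oc4c(OC)cc(OC)cc4OC)cc3OC)cc2OC)C1=O | intermediate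
20 | 4-[(A–D aryloxy)ethynyl]-2,3,4-trimethoxycyclobut-2-en-1-one (racemic) | COC1=C(OC)C(OC)(C#COc2c(OC)cc(Oc3c(OC)c(OC)c(OC)cc3Oc3c(OC)cc(Oc4c(OC)cc(OC)cc4OC)cc3OC)cc2OC)C1=O | intermediate
21 | 4-[(Z)-2-(A–D aryloxy)ethenyl]-2,3,4-trimethoxycyclobut-2-en-1-one (racemic) | COC1=C(OC)C(OC)(/C=C\Oc2c(OC)cc(Oc3c(OC)c(OC)c(OC)cc3Oc3c(OC)cc(Oc4c(OC)cc(OC)cc4OC)cc3OC)cc2OC)C1=O | intermediate
22 | (3Z,5Z)-6-(A–D aryloxy)-2,3,4-trimethoxyhexa-1,3,5-trien-1-one (not isolated) | O=C=C(OC)/C(OC)=C(OC)\C=C/Oc1c(OC)cc(Oc2c(OC)c(OC)c(OC)cc2Oc2c(OC)cc(Oc3c(OC)cc(OC)cc3OC)cc2OC)cc1OC | intermediate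
23 | 6-(A–D aryloxy)-2,3,4-trimethoxycyclohexa-2,4-dien-1-one (racemic, not isolated) | COC1=CC(Oc2c(OC)cc(Oc3c(OC)c(OC)c(OC)cc3Oc3c(OC)cc(Oc4c(OC)cc(OC)cc4OC)cc3OC)cc2OC)C(=O)C(OC)=C1OC | intermediate
24 | 6-(A–D aryloxy)-2,3,4-trimethoxyphenol | COc1cc(Oc2c(OC)cc(Oc3c(OC)c(OC)c(OC)cc3Oc3c(OC)cc(Oc4c(OC)cc(OC)cc4OC)cc3OC)cc2OC)c(O)c(OC)c1OC | intermediate
25 | (3,4,5-trimethoxyphenyl)boronic acid | COc1cc(B(O)O)cc(OC)c1OC | starting material
26 | 5-bromo-1,3-dimethoxy-2-(3,4,5-trimethoxyphenoxy)benzene | COc1cc(Br)cc(OC)c1Oc1cc(OC)c(OC)c(OC)c1 | intermediate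
27 | 1-(A–D aryloxy)-2-[3,5-dimethoxy-4-(3,4,5-trimethoxyphenoxy)phenoxy]-3,4,5-trimethoxybenzene | COc1cc(Oc2c(OC)cc(Oc3c(OC)c(OC)c(OC)cc3Oc3c(OC)cc(Oc4c(OC)cc(OC)cc4OC)cc3OC)cc2OC)c(Oc2cc(OC)c(Oc3cc(OC)c(OC)c(OC)c3)c(OC)c2)c(OC)c1OC | intermediate
28 | CNP0292517.0, the octadecaphenol of 27 | Oc1cc(O)c(Oc2cc(O)c(Oc3cc(O)c(O)c(O)c3Oc3cc(O)c(Oc4cc(O)c(O)c(O)c4Oc4cc(O)c(Oc5cc(O)c(O)c(O)c5)c(O)c4)c(O)c3)c(O)c2)c(O)c1 | target

Total step count: 16. Longest linear sequence: 15 steps (steps 1–13, 15 and 16; step 14 is a one-step side branch).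

**Steps most likely to fail**

Step 13. The 6π closure may be slowed because the aryloxy group on the Z terminus points into the forming ring, so the dienylketene may be lost to dimerization or to adventitious nucleophiles before it closes.

Step 15. The phenoxide of 24, flanked by an aryloxy and a methoxy group on a five-ring scaffold, may enter the copper cycle too slowly, so that protodebromination of 26 and oxidative decay of the electron-rich phenol dominate at 100 °C. The fallback reverses the role of the F–G unit and works at room temperature. It sets out from 26: bromine–lithium exchange (n-BuLi, THF, −78 °C) gives the aryllithium F1, trimethyl borate gives the lithium trimethoxyborate F2, and aqueous HCl gives the boronic acid F3. Chan–Lam–Evans coupling of F3 with 24 (Cu(OAc)2, pyridine, 4 Å molecular sieves, CH2Cl2, air) returns to the route at 27.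

Step 16. Cleavage may stall at partly methylated stages across eighteen sites, and the free polyphenol with its pyrogallol-type rings may oxidize in air during isolation. The fallback is a capture-and-release sequence that sets out from 27. After BBr3 treatment and aqueous quench, the crude 28 is not purified but peracetylated (Ac2O, pyridine) to the octadecaacetate F4. F4 is stable on silica and can be separated from under-demethylated material, which is resubmitted. Deacetylation with catalytic K2CO3 in degassed methanol under argon returns to the route at 28.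

**Further compounds**
F1 | step 15 | [3,5-dimethoxy-4-(3,4,5-trimethoxyphenoxy)phenyl]lithium | [Li]c1cc(OC)c(Oc2cc(OC)c(OC)c(OC)c2)c(OC)c1
F2 | step 15 | lithium [3,5-dimethoxy-4-(3,4,5-trimethoxyphenoxy)phenyl]trimethoxyborate | [Li+].CO[B-](OC)(OC)c1cc(OC)c(Oc2cc(OC)c(OC)c(OC)c2)c(OC)c1
F3 | step 15 | [3,5-dimethoxy-4-(3,4,5-trimethoxyphenoxy)phenyl]boronic acid | COc1cc(B(O)O)cc(OC)c1Oc1cc(OC)c(OC)c(OC)c1
F4 | step 16 | octadecaacetate of 28 | CC(=O)Oc1cc(OC(C)=O)c(Oc2cc(OC(C)=O)c(Oc3cc(OC(C)=O)c(OC(C)=O)c(OC(C)=O)c3Oc3cc(OC(C)=O)c(Oc4cc(OC(C)=O)c(OC(C)=O)c(OC(C)=O)c4Oc4cc(OC(C)=O)c(Oc5cc(OC(C)=O)c(OC(C)=O)c(OC(C)=O)c5)c(OC(C)=O)c4)c(OC(C)=O)c3)c(OC(C)=O)c2)c(OC(C)=O)c1
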